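## Structural features

The target is a single carbocycle, a cyclohexene in which every ring carbon is functionalised: C1 (quaternary, bearing the exocyclic C7H2–OBz), C2 (CH–OBz), C3 (CH–OH), C4=C5 and C6, with an oxirane cis-fused across C1–C6 (a 7-oxabicyclo[4.1.0]hept-4-ene). Four stereocentres stand in a row, C6–C1–C2–C3, one of them quaternary. The oxirane oxygen and the C3 hydroxyl lie on one ring face, the C2 benzoate and C7 on the other, so O2 and O3 are trans; the absolute configuration is 1S,2S,3R,6S. The oxirane is a vinyl oxirane (C6 is allylic) and tertiary at C1, the allylic C3 hydroxyl sits next to an ester that can migrate onto it, and loss of water or benzoic acid from the ring leads to an arene. Acid, strong base and heat must therefore be avoided late in the route. The carbon skeleton is trivial (a six-membered ring plus one carbon); the difficulty is to place five oxygen atoms with full relative and absolute control and to tell O2, O3 and O7 apart. The C1–C6 oxirane together with C4=C5 is what remains of a 1-substituted benzene oxide, and the trans C2–O/C3–O pair is what an oxirane across C2–C3, on the face opposite the first oxirane, gives when opened at allylic C3. The C7 hydroxyl is homoallylic to C2=C3 of that benzene oxide and can steer an oxidant to it; because the benzene oxide racemises through an achiral oxepin, one enantioselective oxygen transfer can set all four stereocentres.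

## Logic of the disconnections

**16 ⇒ 15.** The O3–CH2Ar bond of an ether is added in thought, so that the free C3 hydroxyl of 16 becomes a masked one in 15. O3 must be masked while O2 is acylated, because with both hydroxyls free an acyl group would go to the less hindered allylic O3. No skeletal simplification results, but the O2/O3 problem becomes a question of order. The forward step must free O3 under neutral, non-nucleophilic conditions that spare two benzoates, the vinyl oxirane and the alkene and do not let the C2 benzoate migrate.

**15 ⇒ 14 + 11.** The C2 oxygen–acyl bond is cut. This leaves 14 with one free secondary hydroxyl, so the acylation has no regiochemical choice. The forward step must acylate a hindered alcohol next to a quaternary carbon without acid.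

**14 ⇒ 12 + 13.** The C3–O(ether) bond is cut and O2 is joined back to C3, giving the C2–C3 oxirane of 12 and 13 as the oxygen nucleophile. This cut accounts for the trans O2/O3 pair and removes two stereocentres as independent problems, since both now follow from one oxirane. The forward opening must occur at C3 only, with inversion, and must leave the second vinyl oxirane (C1–C6, allylic at C6) closed. Opening the (1S,2S,3S,6S) dioxide at C3 with inversion gives exactly the 1S,2S,3R,6S pattern of 16, so the structures are consistent.

**12 ⇒ 10 + 11.** The C7 oxygen–acyl bond is cut. The ester is placed before the oxirane opening because it lowers the basicity of the neighbouring C1–C6 oxirane oxygen and shields C6. The forward step must be a base-buffered acylation of a primary alcohol.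

**10 ⇒ 8 (through 9).** The C2–O and C3–O bonds of the second oxirane and the C1–C6 ring bond are cut. Removing the oxirane oxygen leaves 9, whose C1–C6 bond opens in a retro-6π electrocyclisation to 8, an achiral monocycle with no stereocentre. Two rings, three bonds and four stereocentres disappear in one retrosynthetic move. The forward step must select one enantiomer of a rapidly racemising minor tautomer, one of its two alkenes and one face, under acid-free conditions.

**8 ⇒ 6.** The C2=C3 and C4=C5 alkenes of 9, the closed valence tautomer with which 8 is in exchange, are traced to two H–C–C–Br units: bromine on C3 and C4, hydrogen on C2 and C5. This turns a labile arene oxide into an ordinary saturated oxirane. The forward step needs two anti eliminations with a base too weak and too hindered to attack the oxirane or form the C7 alkoxide.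

**6 ⇒ 5.** The two C–O bonds of the C1–C6 oxirane are cut back to a trisubstituted alkene. The oxirane is introduced late so that it never meets a Lewis-acidic hydride or traces of hydrogen bromide. The forward step is an epoxidation of the only alkene left; its facial sense is irrelevant.

**5 ⇒ 4.** C7 is returned to the ester oxidation level. Keeping C7 as an ester through the dibromination is deliberate: the conjugated ester deactivates its own alkene, whereas in the allylic alcohol the trisubstituted alkene would be the more nucleophilic of the two and would compete for bromine. The forward step is a 1,2-reduction that leaves secondary bromides untouched.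

**4 ⇒ 3.** The two C–Br bonds at C3 and C4 are cut back to the isolated alkene. The forward step must brominate the electron-rich isolated alkene and not the conjugated one.

**3 ⇒ 1 + 2.** The C1–C2 and C5–C6 ring bonds are cut in a retro-[4+2] sense, which gives two commercial four-carbon and three-carbon pieces and places the carboxyl carbon on the future quaternary centre. The forward step needs only heat and exclusion of air.

## Other disconnections considered

Alternative 1: The cut is the ring bond C1–C2, which opens the carbocycle to the acyclic (Z)-enynal A2.

- **Forward step:** Ni(cod)2 (zerovalent nickel), an N-heterocyclic carbene and Et3SiH would couple alkyne and aldehyde through an oxanickelacycle. Silane cleavage and reductive elimination would give A1, with an exocyclic methylene at C1 and three different ethers on O2, O3 and O6.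
- **In favour:** C3 and C6 are made in the acyclic precursor by established asymmetric chemistry, so the absolute configuration does not depend on an untested enantioselective step. On this point the alternative is better than the chosen plan. O2, O3 and O6 leave the key step fully differentiated, which is equal or better than relying on the regiochemistry of step 8. The cyclisation is a known reaction type for alkynals.
- **Against:** C2 must be set trans to the C3 ether by substrate control alone, and A2 is an epimerisable α-alkoxy aldehyde with a cis-enyne. A1 has neither the C1–C6 oxirane nor the C7 oxygen. The exocyclic alkene would have to be epoxidised on the face opposite O6 and the oxirane then moved into the ring by a Payne migration. Silyl removal, two acylations and an ether cleavage would follow.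
- **Comparison:** Structurally it builds the ring from a chain and adds the oxirane afterwards, whereas the chosen plan keeps an intact six-membered ring throughout. Mechanistically it is an organometallic reductive coupling against a pericyclic closure plus oxo transfer. In step count it would be clearly longer, both before A2 and after A1.

Alternative 2: The cut removes the C3–O and C6–O bonds, leading back to the spiro-epoxy cyclohexadiene benzoate A4.

- **Forward step:** Tetraphenylporphyrin-sensitised singlet oxygen would add suprafacially across C3=C4–C5=C6, anti to the C2 benzoate, to give the endoperoxide A3. Reduction of the O–O bond, base-induced migration of the oxirane from C1–C7 to C1–C6 and acylation of the released C7 hydroxyl would complete the target.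
- **In favour:** The [4+2] addition of singlet oxygen to a cyclohexadiene is a dependable, known reaction. It sets O3 and O6 cis in one step. The C2 benzoate is in place from the start, so there is no O2/O3 differentiation problem; this is better than the chosen plan. Only three operations would follow the key step, which is equal or slightly better than four.
- **Against:** A4 is one proton transfer from an aromatic isomer: ionisation of the allylic spiro-oxirane gives a pentadienyl cation that aromatises. Nothing in the sequence creates absolute configuration, so A4 would have to be made enantiopure with two adjacent stereocentres, one of them spiro-quaternary. In the basic migration step the C3 alkoxide sits beside the C2 benzoate, which invites acyl migration.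
- **Comparison:** Structurally both plans treat the ring as an oxidised arene-type diene. Mechanistically both rest on a pericyclic step, and this one is precedented where step 6 is not. In step count it is equal after the key step but probably worse before it, and its precursor is more fragile than 8.

Alternative 3: The cut is the C1–O bond of the C1–C6 oxirane in an acyclic setting, with the ring later closed at C4=C5.

- **Forward step:** NaH would convert the C6 hydroxyl of the terminal 2,2-disubstituted oxirane A6 into an alkoxide. It would attack C1 with inversion and release the C7 alkoxide, giving the trisubstituted vinyl oxirane A5. Ring-closing metathesis of the two vinyl groups of A5 with RuCl2(=CHPh)(PCy3)(H2IMes), the second-generation Grubbs catalyst, would then form C4=C5.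
- **In favour:** Every stereocentre comes from acyclic asymmetric reactions of known type. The equilibrium should favour the more substituted oxirane and the primary alkoxide. O2 and O3 carry orthogonal ethers, and C7–OH appears free when needed. In predictability of absolute configuration and in precedent for each step it is equal or better than the chosen plan.
- **Against:** The substitution takes place at a fully substituted carbon and is reversible. Silyl migration can compete under NaH. A6 needs a long linear sequence with four stereocentres, including the tetrasubstituted oxirane carbon. After A5 there remain metathesis (slowed by allylic ethers), two acylations and two deprotections.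
- **Comparison:** Structurally the ring is made last, from a chain. Mechanistically it is a polar substitution against electrocyclisation plus oxo transfer. In step count it would be roughly twice as long as the chosen plan.

Key step: step 6

Remark: the oxepin and the benzene oxide are valence tautomers in fast exchange at every temperature used, so step 5 is taken to deliver them as one substance, numbered once as the oxepin 8; the benzene oxide is numbered 9 in step 6, where it is the tautomer that reacts on.

Remark: from compound 6 onwards, names use the ring locants C1–C6 defined above (position 7 of the bicyclic names is the oxirane oxygen, while C7 in the text is the exocyclic CH2). The sense of induction of the bishydroxamic acid on this new substrate class cannot be derived from first principles, so the (R,R)-ligand is written and its mirror image is to be used if the opposite sense is needed.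

## Route

Step 1
Reactants: 1 buta-1,3-diene; 2 methyl propiolate
Product: 3 methyl cyclohexa-1,4-diene-1-carboxylate
Conditions: 1 (3 equiv), toluene, BHT (cat.), sealed tube, 110 °C
Reagents that add atoms: none
Why: Thermal Diels–Alder [4+2] cycloaddition of the s-cis diene to the electron-poor alkyne forms both new ring bonds at once and gives the skipped diene directly; no stereocentre arises. Excess diene and a radical inhibitor suppress polymerisation, and exclusion of air prevents aromatisation.

Step 2
Reactants: 3 methyl cyclohexa-1,4-diene-1-carboxylate
Product: 4 methyl (4RS,5RS)-4,5-dibromocyclohex-1-ene-1-carboxylate (racemic trans-dibromide)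
Conditions: Br2 (1.0 equiv), CH2Cl2, −78 °C; aq. Na2S2O3
Reagents that add atoms: bromine, BrBr
Why: Electrophilic anti addition through a bromonium ion takes place at the isolated, electron-rich alkene, because the conjugated alkene is deactivated by the ester, and one equivalent at low temperature guards against over-bromination. The trans-dibromide is racemic; its two stereocentres only carry leaving groups and disappear in step 5.

Step 3
Reactants: 4 methyl (4RS,5RS)-4,5-dibromocyclohex-1-ene-1-carboxylate
Product: 5 [(4RS,5RS)-4,5-dibromocyclohex-1-en-1-yl]methanol
Conditions: i-Bu2AlH (2.5 equiv), CH2Cl2, −78 °C; aq. KNaC4H4O6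
Reagents that add atoms: none
Why: 1,2-Reduction of the conjugated ester by the electrophilic aluminium hydride stops at the allylic alcohol; secondary alkyl bromides and the trisubstituted alkene are inert at this temperature.

Step 4
Reactants: 5 [(4RS,5RS)-4,5-dibromocyclohex-1-en-1-yl]methanol
Product: 6 [(3R*,4R*)-3,4-dibromo-7-oxabicyclo[4.1.0]heptan-1-yl]methanol (racemic; either oxirane diastereomer)
Conditions: mCPBA (1.2 equiv), NaHCO3, CH2Cl2, 0 °C
Reagents that add atoms: mCPBA, O=C(OO)c1cccc(Cl)c1
Why: Prilezhaev epoxidation of the only alkene, a trisubstituted allylic-alcohol alkene, with NaHCO3 buffering the acid. The oxirane is necessarily cis-fused, and its orientation relative to the bromines does not matter because both diastereomers converge in step 5.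

Step 5
Reactants: 6 [(3R*,4R*)-3,4-dibromo-7-oxabicyclo[4.1.0]heptan-1-yl]methanol
Product: 8 2-(hydroxymethyl)oxepin, via allylic monobromide 7 (not isolated)
Conditions: DBU (3 equiv), THF, 0 °C → rt, dark; filtration, Et3N-treated Al2O3 (basic), cold
Reagents that add atoms: none
Why: Two successive E2 dehydrobrominations take the ring CH2 hydrogens anti to each bromide (the hydrogen on the bromine-bearing neighbour is not anti, so no vinyl bromide should form), as in the classical arene oxide synthesis by double elimination. The 2,4-diene oxide that the second elimination leaves is the closed valence tautomer of 8 and exchanges with it by thermal disrotatory 6π ring opening faster than it can be handled, so the material isolated is this one equilibrating substance, named as the oxepin. The amidine is too weak a base to make the C7 alkoxide, so oxirane migration and ether formation should stay slow, and all earlier stereocentres are erased in achiral 8.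

Step 6
Reactants: 8 2-(hydroxymethyl)oxepin
Product: 10 [(1S,2S,3S,6S)-1,6:2,3-diepoxycyclohex-4-en-1-yl]methanol, via 1-(hydroxymethyl)benzene oxide 9 (not isolated)
Conditions: VO(O-i-Pr)3 (2 mol %, pentavalent vanadium), (R,R)-cyclohexane-1,2-diamine-derived bishydroxamic acid with bulky diarylacetyl groups (4 mol %), cumene hydroperoxide (1.1 equiv), toluene, 0 °C
Reagents that add atoms: cumene hydroperoxide, CC(C)(OO)c1ccccc1
Why: Proposed new method: 8 and racemic 9 interconvert by thermal disrotatory 6π electrocyclisation of the O–C1=C2–C3=C4–C5=C6 triene, which forms C1–C6 and in one event closes the six-membered carbocycle and contracts the oxygen bridge to the cis-fused oxirane; this exchange is far faster than any oxidation, so the two enantiomers of 9 remain in equilibrium throughout (Curtin–Hammett). The C7 hydroxyl exchanges onto the pentavalent vanadium centre that carries the C2-symmetric bishydroxamate and the bound cumyl peroxide, and the peroxide oxygen is passed to C2=C3 in a concerted, cis-specific oxygen-atom transfer that closes the second oxirane by forming C2–O and C3–O on one face. The closest known reaction type is the vanadium–bishydroxamic acid epoxidation of homoallylic alcohols with cumene hydroperoxide; the new element is that the homoallylic alkene exists only in a minor, racemising valence tautomer. C1 and C6 are cis through the disrotatory closure, and C2 and C3 are set syn to C7, hence anti to the first oxirane, because the short C7–O–V tether reaches only the ring face on which C7 stands. Since each enantiomer of 9 offers only that one face, the ligand's choice between the enantiotopic alkene faces is at the same time a choice of enantiomer and fixes the absolute configuration of all four centres. Regioselectivity for C2=C3 over C4=C5 follows from tether length (homoallylic against bishomoallylic). The step also needs chemoselectivity against the enol-ether alkenes of 8 and against aromatisation, which the strongly donating ligand (low Lewis acidity at vanadium), the absence of Brønsted acid and a limiting amount of hydroperoxide are meant to secure.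

Step 7
Reactants: 10 [(1S,2S,3S,6S)-1,6:2,3-diepoxycyclohex-4-en-1-yl]methanol; 11 benzoyl chloride
Product: 12 [(1S,2S,3S,6S)-1,6:2,3-diepoxycyclohex-4-en-1-yl]methyl benzoate
Conditions: 11 (1.1 equiv), Et3N, DMAP (cat.), CH2Cl2, −20 → 0 °C
Reagents that add atoms: none
Why: DMAP-catalysed acylation of the primary alcohol with the amine taking up HCl, so that neither oxirane meets acid and no stereocentre is touched. The ester also lowers the basicity of the adjacent C1–C6 oxirane oxygen, which prepares the site selectivity of step 8.

Step 8
Reactants: 12 [(1S,2S,3S,6S)-1,6:2,3-diepoxycyclohex-4-en-1-yl]methyl benzoate; 13 4-methoxybenzyl alcohol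
Product: 14 [(1R,2S,3R,6S)-2-hydroxy-3-(4-methoxybenzyloxy)-7-oxabicyclo[4.1.0]hept-4-en-1-yl]methyl benzoate
Conditions: 13 (3 equiv), BF3·OEt2 (0.2 equiv), CH2Cl2, −40 °C; Et3N quench
Reagents that add atoms: none
Why: Lewis acid-activated SN2 opening of a vinyl oxirane by an alcohol at allylic C3 with inversion places the new C3–O bond on the face of the C1–C6 oxirane while C2 keeps its oxygen, which gives the trans O2/O3 pair. C2 is not allylic and is flanked by quaternary C1; the C1–C6 oxirane is less basic (β-acyloxy) and attack at C6 would have to pass the C7H2OBz group on the same face.

Step 9
Reactants: 14 [(1R,2S,3R,6S)-2-hydroxy-3-(4-methoxybenzyloxy)-7-oxabicyclo[4.1.0]hept-4-en-1-yl]methyl benzoate; 11 benzoyl chloride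
Product: 15 [(1S,2S,3R,6S)-2-(benzoyloxy)-3-(4-methoxybenzyloxy)-7-oxabicyclo[4.1.0]hept-4-en-1-yl]methyl benzoate
Conditions: 11 (2 equiv), pyridine, DMAP (0.2 equiv), CH2Cl2, 0 °C → rt
Reagents that add atoms: none
Why: DMAP-catalysed acylation of the only free hydroxyl; the C2–O bond is not broken, so configuration is retained. Any benzoyl shift between O7 and O2 beforehand would be harmless, because both oxygens end up benzoylated.

Step 10
Reactants: 15 [(1S,2S,3R,6S)-2-(benzoyloxy)-3-(4-methoxybenzyloxy)-7-oxabicyclo[4.1.0]hept-4-en-1-yl]methyl benzoate
Product: 16 [(1S,2S,3R,6S)-2-(benzoyloxy)-3-hydroxy-7-oxabicyclo[4.1.0]hept-4-en-1-yl]methyl benzoate (target, CNP0285759.2)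
Conditions: DDQ (1.3 equiv), CH2Cl2–aq. NaH2PO4/Na2HPO4 buffer pH 7 (10:1), 0 °C
Reagents that add atoms: none
Why: Oxidative cleavage of the electron-rich benzyl ether by DDQ proceeds by hydride abstraction to an oxocarbenium ion that water hydrolyses; benzoates, oxirane and alkene are not attacked. The neutral buffer takes up the acidic hydroquinone, so the vinyl oxirane should survive and the C2 benzoate should not migrate.

## Compound list

1 | buta-1,3-diene | C=CC=C | starting material
2 | methyl propiolate | C#CC(=O)OC | starting material
3 | methyl cyclohexa-1,4-diene-1-carboxylate | COC(=O)C1=CCC=CC1 | intermediate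
4 | methyl (4RS,5RS)-4,5-dibromocyclohex-1-ene-1-carboxylate (racemic trans-dibromide, one enantiomer drawn) | COC(=O)C1=CC[C@@H](Br)[C@H](Br)C1 | intermediate
5 | [(4RS,5RS)-4,5-dibromocyclohex-1-en-1-yl]methanol (racemic, one enantiomer drawn) | OCC1=CC[C@@H](Br)[C@H](Br)C1 | intermediate
6 | [(3R*,4R*)-3,4-dibromo-7-oxabicyclo[4.1.0]heptan-1-yl]methanol (racemic; either oxirane diastereomer, the one with the oxirane cis to Br on C4 drawn) | OC[C@]12O[C@H]1C[C@@H](Br)[C@H](Br)C2 | intermediate
7 | (4-bromo-7-oxabicyclo[4.1.0]hept-2-en-1-yl)methanol (allylic monobromide, racemic; the 3-bromo-4-ene regioisomer is equally possible and converges) | OC[C@]12O[C@H]1C[C@@H](Br)C=C2 | intermediate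
8 | 2-(hydroxymethyl)oxepin (achiral; handled in fast exchange with its closed valence tautomer 9) | OCC1=CC=CC=CO1 | intermediate
9 | 1-(hydroxymethyl)benzene oxide, (7-oxabicyclo[4.1.0]hepta-2,4-dien-1-yl)methanol (racemic, in equilibrium with 8; the (1S,6S) enantiomer consumed in step 6 is drawn) | OC[C@]12O[C@H]1C=CC=C2 | intermediate
10 | [(1S,2S,3S,6S)-1,6:2,3-diepoxycyclohex-4-en-1-yl]methanol (1-(hydroxymethyl) anti-benzene dioxide) | OC[C@]12O[C@H]1C=C[C@@H]3O[C@H]23 | intermediate
11 | benzoyl chloride | O=C(Cl)c1ccccc1 | starting material
12 | [(1S,2S,3S,6S)-1,6:2,3-diepoxycyclohex-4-en-1-yl]methyl benzoate | O=C(OC[C@]12O[C@H]1C=C[C@@H]3O[C@H]23)c1ccccc1 | intermediate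
13 | 4-methoxybenzyl alcohol | COc1ccc(CO)cc1 | starting material
14 | [(1R,2S,3R,6S)-2-hydroxy-3-(4-methoxybenzyloxy)-7-oxabicyclo[4.1.0]hept-4-en-1-yl]methyl benzoate | O=C(OC[C@]12O[C@H]1C=C[C@@H](OCc3ccc(OC)cc3)[C@@H]2O)c1ccccc1 | intermediate
15 | [(1S,2S,3R,6S)-2-(benzoyloxy)-3-(4-methoxybenzyloxy)-7-oxabicyclo[4.1.0]hept-4-en-1-yl]methyl benzoate | O=C(OC[C@]12O[C@H]1C=C[C@@H](OCc3ccc(OC)cc3)[C@@H]2OC(=O)c2ccccc2)c1ccccc1 | intermediate
16 | [(1S,2S,3R,6S)-2-(benzoyloxy)-3-hydroxy-7-oxabicyclo[4.1.0]hept-4-en-1-yl]methyl benzoate | O=C(OC[C@]12O[C@H]1C=C[C@@H](O)[C@@H]2OC(=O)c1ccccc1)c1ccccc1 | target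

## Step count and least certain steps

Total: 10 steps. Longest linear sequence: 10 steps (1 and 2 to 16); 11 and 13 enter as single building blocks.

**Step 6 (key step, new method).** Three processes can defeat it.
- Oxygen transfer to the oxepin tautomer, whose C1=C2 enol-ether alkene is allylic to the same vanadium alkoxide, would be followed by ring cleavage to an open-chain dienedial.
- The ligand may discriminate poorly between the two enantiomers of 9, because the quaternary C1 and the fused oxirane sit unusually close to the metal.
- Vanadium may act as a Lewis acid and aromatise the arene oxide.

The fallback uses only known reaction types and sets out from 8. Tetraphenylporphyrin-sensitised photo-oxygenation (O2, visible light, CH2Cl2, −30 °C) should add singlet oxygen in a [4+2] sense across C2 and C5 of the benzene oxide tautomer, anti to the oxirane, to give the racemic anti-endoperoxide F1. Deoxygenation with P(OMe)3 is expected to attack the less hindered peroxide oxygen on C5, after which the C2 alkoxide closes onto C3 with shift of the alkene to C4=C5. This gives the racemic anti-dioxide, that is 10 together with its mirror-image dioxide F2. Preparative chromatography on a chiral stationary phase (amylose tris(3,5-dimethylphenylcarbamate)) would separate the two, and the route is rejoined at 10.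

**Step 5.** The arene oxide may aromatise to phenolic material on traces of acid during isolation. With the hydroxyl free, slow intramolecular displacement of a bromide or oxirane migration may compete with the second elimination. The fallback sets out from 6. Silylation (TBSCl, imidazole, DMF) gives the tert-butyldimethylsilyl ether F3. The same DBU elimination then gives 2-[(tert-butyldimethylsilyloxy)methyl]oxepin F4, which has no nucleophilic oxygen and is easier to purify. Bu4NF in THF at 0 °C removes the silyl group under basic conditions and returns to 8.

**Step 8.** The Lewis acid may ionise 13 to its benzylic cation (self-etherification) faster than it activates the oxirane. If a stronger acid is needed, opening of the C1–C6 oxirane at C6, participation by the C7 benzoate or conjugate addition at C5 may intrude. The fallback sets out from 12 and replaces the alcohol by water. Mild hydrolysis (THF–H2O, cat. HClO4, 0 °C) should open the C2–C3 oxirane at C3 to the trans-2,3-diol F5. The less hindered allylic C3 hydroxyl is silylated selectively (TESCl, imidazole, −20 °C) to the C3 triethylsilyl ether F6. Benzoylation with 11 (pyridine, DMAP) gives the C2 benzoate F7, and buffered HF·pyridine in THF–pyridine at 0 °C removes the silyl group. This rejoins the route at 16 and bypasses 14 and 15.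

**Step 10.** The quinone may go on to oxidise the liberated allylic C3 alcohol to an enone. The acidic hydroquinone may open the vinyl oxirane. The C2 benzoate may shift to O3 on work-up. The fallback sets out from 12 and avoids any oxidant. Levulinic acid (excess, CH2Cl2, rt) opens the C2–C3 oxirane at C3 in the way carboxylic acids open anti-benzene dioxides, giving the C3 levulinate F8. Benzoylation with 11 (pyridine, DMAP, 0 °C) gives the C2 benzoate C3 levulinate F9. Hydrazine acetate in CH2Cl2–MeOH at 0 °C removes the levulinoyl group selectively in the presence of benzoates and rejoins the route at 16.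

## Further compounds

F1 | step 6 | 2,5-epidioxy-1,6-epoxy-1-(hydroxymethyl)cyclohex-3-ene, anti-endoperoxide (racemic; enantiomer leading to 10 drawn) | OC[C@]12O[C@H]1[C@H]1C=C[C@@H]2OO1
F2 | step 6 | [(1R,2R,3R,6R)-1,6:2,3-diepoxycyclohex-4-en-1-yl]methanol (mirror image of 10) | OC[C@@]12O[C@@H]1C=C[C@H]3O[C@@H]23
F3 | step 5 | tert-butyl{[(3R*,4R*)-3,4-dibromo-7-oxabicyclo[4.1.0]heptan-1-yl]methoxy}dimethylsilane (racemic) | CC(C)(C)[Si](C)(C)OC[C@]12O[C@H]1C[C@@H](Br)[C@H](Br)C2
F4 | step 5 | 2-[(tert-butyldimethylsilyloxy)methyl]oxepin | CC(C)(C)[Si](C)(C)OCC1=CC=CC=CO1
F5 | step 8 | [(1R,2S,3R,6S)-2,3-dihydroxy-7-oxabicyclo[4.1.0]hept-4-en-1-yl]methyl benzoate | O=C(OC[C@]12O[C@H]1C=C[C@@H](O)[C@@H]2O)c1ccccc1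
F6 | step 8 | [(1R,2S,3R,6S)-2-hydroxy-3-(triethylsilyloxy)-7-oxabicyclo[4.1.0]hept-4-en-1-yl]methyl benzoate | O=C(OC[C@]12O[C@H]1C=C[C@@H](O[Si](CC)(CC)CC)[C@@H]2O)c1ccccc1
F7 | step 8 | [(1S,2S,3R,6S)-2-(benzoyloxy)-3-(triethylsilyloxy)-7-oxabicyclo[4.1.0]hept-4-en-1-yl]methyl benzoate | O=C(OC[C@]12O[C@H]1C=C[C@@H](O[Si](CC)(CC)CC)[C@@H]2OC(=O)c2ccccc2)c1ccccc1
F8 | step 10 | [(1R,2S,3R,6S)-2-hydroxy-3-(4-oxopentanoyloxy)-7-oxabicyclo[4.1.0]hept-4-en-1-yl]methyl benzoate | O=C(OC[C@]12O[C@H]1C=C[C@@H](OC(=O)CCC(C)=O)[C@@H]2O)c1ccccc1
F9 | step 10 | [(1S,2S,3R,6S)-2-(benzoyloxy)-3-(4-oxopentanoyloxy)-7-oxabicyclo[4.1.0]hept-4-en-1-yl]methyl benzoate | O=C(OC[C@]12O[C@H]1C=C[C@@H](OC(=O)CCC(C)=O)[C@@H]2OC(=O)c2ccccc2)c1ccccc1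
A1 | alternative 1 | 1-methylenecyclohex-4-ene-2,3,6-triol 2-triethylsilyl 3-(4-methoxybenzyl) 6-tert-butyldimethylsilyl triether (target locants) | C=C1[C@@H](O[Si](CC)(CC)CC)[C@H](OCc2ccc(OC)cc2)C=C[C@@H]1O[Si](C)(C)C(C)(C)C
A2 | alternative 1 | (Z)-5-(tert-butyldimethylsilyloxy)-2-(4-methoxybenzyloxy)hept-3-en-6-ynal | C#C[C@@H](O[Si](C)(C)C(C)(C)C)/C=C\[C@@H](OCc1ccc(OC)cc1)C=O
A3 | alternative 2 | spiro-epoxy 2,3-dioxabicyclo[2.2.2]oct-5-ene benzoate (endoperoxide) | C1O[C@]12[C@@H](OC(=O)c4ccccc4)[C@H]3C=C[C@@H]2OO3
A4 | alternative 2 | 1-oxaspiro[2.5]octa-5,7-dien-4-yl benzoate | C1O[C@]12[C@@H](OC(=O)c3ccccc3)C=CC=C2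
A5 | alternative 3 | {2-[2-(tert-butyldimethylsilyloxy)-1-(4-methoxybenzyloxy)but-3-en-1-yl]-3-vinyloxiran-2-yl}methanol | OC[C@@]1(O[C@H]1C=C)[C@@H](OCc1ccc(OC)cc1)[C@H](O[Si](C)(C)C(C)(C)C)C=C
A6 | alternative 3 | 1-{2-[2-(tert-butyldimethylsilyloxy)-1-(4-methoxybenzyloxy)but-3-en-1-yl]oxiran-2-yl}prop-2-en-1-ol | C=C[C@H](O)[C@]1(CO1)[C@@H](OCc1ccc(OC)cc1)[C@H](O[Si](C)(C)C(C)(C)C)C=C
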